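Assumption: the SMILES has no stereodescriptor, and the only stereogenic element is the C8–C8'' axis. I target the (aR) = (M) atropisomer, with torsion C7–C8–C8''–C7'' ≈ –90°. The enantiomeric catalyst in Step 1 gives (aS) by the same route.

## Retrosynthetic overview
1. The obvious plan, a flavone–flavone Suzuki or Ullmann coupling at C8–C8'' followed by resolution, is avoided. The target is treated as a mono-methylated C2-symmetric dimer.
2. The single 7-OMe comes from mono-Mitsunobu methylation of two homotopic 7-OH groups. Any single methylation gives the same compound.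
3. Both pyranone C-rings, with their B-rings attached, come from one two-directional Pd/CO carbonylative alkyne annulation of a 3,3'-diiodo-2,2'-biphenol.
4. The axis is set in Step 1 by catalytic enantioselective aerobic ortho–ortho oxidative homocoupling of 3,5-bis(benzyloxy)phenol.
5. Ring order: the A and A'' rings are bought, the axis is formed next, and the C and C'' rings are then closed together with the B rings delivered on the alkyne.

Descriptor note: 2, 3, 6 and 7 are C2-symmetric. In 8 and 9, C8a outranks C7 in both halves. The same spatial arrangement is therefore (aR)/(M) in every compound.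

## Route

**Step 1**
Reactants: 1, 3,5-bis(benzyloxy)phenol (2 molecules)
Product: 2, (aR)-4,4',6,6'-tetrakis(benzyloxy)-[1,1'-biphenyl]-2,2'-diol
Conditions: chiral dinuclear oxovanadium(V) Schiff-base catalyst (5–10 mol %, the enantiomer that gives the target atropisomer), made as the unlike diastereomer from 3,3'-diformyl-BINOL, tert-leucine and VOSO4; O2 (1 atm), CH2Cl2, 25–30 °C, 48–72 h, no acid additive; recrystallise to ≥99% ee. The sense of induction is confirmed by anomalous-dispersion X-ray of 3.
Reagents that add atoms: none
Why: Proposed new method: enantioselective V(V)-catalysed aerobic oxidative phenol coupling, established for 2-naphthols, resorcinols, hydroxycarbazoles and simple phenols, is extended to a 3,5-dialkoxyphenol, in which both phenols bind as V-phenoxides in the chiral bimetallic pocket, one-electron oxidation and radical C–C coupling can only occur ortho to each V–O bond (the para carbon is out of reach and sits between two OBn groups), and rearomatisation in the pocket fixes the new tetra-ortho-oxygenated axis as (aR).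

**Step 2**
Reactants: 2
Product: 3, (aR)-4,4',6,6'-tetrakis(benzyloxy)-3,3'-diiodo-[1,1'-biphenyl]-2,2'-diol
Conditions: NIS (2.05 equiv), CH2Cl2–MeCN, –30 → 0 °C, dark
Reagents that add atoms: N-iodosuccinimide, O=C1CCC(=O)N1I
Why: In this electrophilic aromatic iodination C3 is flanked by the small free OH and one OBn while C5 lies between two OBn groups, the same 2-hydroxy-4,6-dialkoxyaryl pattern is known to iodinate ortho to the OH, and the neutral cold conditions avoid acid-induced ipso-protonation so the axis is untouched.

**Step 3**
Reactants: 4, 4-(tert-butoxy)benzaldehyde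
Product: 5, 1-(tert-butoxy)-4-ethynylbenzene
Conditions: Bestmann–Ohira reagent (1.2 equiv), K2CO3, MeOH, rt
Reagents that add atoms: dimethyl (1-diazo-2-oxopropyl)phosphonate, COP(=O)(OC)C(=[N+]=[N-])C(C)=O (supplies the terminal alkyne carbon)
Why: Seyferth–Gilbert homologation (Bestmann–Ohira variant) converts ArCHO into ArC≡CH under mild base that the tert-butyl ether tolerates.

**Step 4**
Reactants: 3; 5 (3 equiv)
Product: 6, (aR)-5,5'',7,7''-tetrakis(benzyloxy)-4',4'''-di-tert-butoxy-8,8''-biflavone
Conditions: PdCl2(dppf) (10 mol %), CO (10 bar), Et2NH–DMF (1:3), Cu-free, 60 °C, 16 h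
Reagents that add atoms: carbon monoxide, [C-]#[O+]
Why: This is a two-fold Pd-catalysed carbonylative Sonogashira coupling/6-endo annulation, the known flavone synthesis from o-iodophenols, in which ArPdI inserts CO (→ C4=O on the former C–I carbon, now C4a), is alkynylated to the o-hydroxyaryl ynone, and Et2NH conjugate addition with displacement by the phenol O (→ O1) closes the pyranone rather than the aurone, while 60 °C leaves the buttressed axis intact.

**Step 5**
Reactants: 6
Product: 7, (aR)-4',4'''-di-tert-butoxy-5,5'',7,7''-tetrahydroxy-8,8''-biflavone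
Conditions: H2 (1 atm), 10% Pd/C, THF–MeOH, rt
Reagents that add atoms: none
Why: Catalytic hydrogenolysis removes the four benzyl ethers, while the aryl tert-butyl ethers, the flavone C2=C3/C4=O unit and the axis are inert at 1 atm and rt.

**Step 6**
Reactants: 7
Product: 8, (aR)-4',4'''-di-tert-butoxy-5,5'',7''-trihydroxy-7-methoxy-8,8''-biflavone
Conditions: MeOH (1.05 equiv), PPh3 (1.1 equiv), DIAD (1.1 equiv), THF, 0 °C → rt; recovered 7 is recycled
Reagents that add atoms: methanol, CO (supplies CH3)
Why: In this Mitsunobu etherification the two 7-OH groups are homotopic so any single methylation gives 8, the C4=O-chelated 5-OH groups do not react, and, as in mono-etherification of BINOL-type 2,2'-diols, the second alkylation is slower because the mono-ether is more hindered and has lost the OH···O⁻-assisted acidity.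

**Step 7**
Reactants: 8
Product: 9, (aR)-cupressuflavone 7-methyl ether (4',4''',5,5'',7''-pentahydroxy-7-methoxy-8,8''-biflavone)
Conditions: TFA–CH2Cl2 (1:3), pentamethylbenzene (10 equiv), 0 °C → rt, 1–2 h
Reagents that add atoms: none
Why: Acidolysis of the aryl tert-butyl ethers (SN1/E1 loss of t-Bu⁺, trapped by the scavenger) leaves the aryl methyl ether intact, and the protonated flavone is deactivated towards ipso-protonation and ring opening, so neither racemisation nor Wessely–Moser isomerisation occurs.

## Compound list
Biaryl axial chirality cannot be written in standard SMILES, so the descriptor is given in the name.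

| No. | Name | SMILES | Role |
|---|---|---|---|
| 1 | 3,5-bis(benzyloxy)phenol | `Oc1cc(OCc2ccccc2)cc(OCc2ccccc2)c1` | starting material |
| 2 | (aR)-4,4',6,6'-tetrakis(benzyloxy)biphenyl-2,2'-diol | `Oc1cc(OCc2ccccc2)cc(OCc2ccccc2)c1-c1c(O)cc(OCc2ccccc2)cc1OCc1ccccc1` | intermediate |
| 3 | (aR)-3,3'-diiodo derivative of 2 | `Oc1c(I)c(OCc2ccccc2)cc(OCc2ccccc2)c1-c1c(O)c(I)c(OCc2ccccc2)cc1OCc1ccccc1` | intermediate |
| 4 | 4-(tert-butoxy)benzaldehyde | `CC(C)(C)Oc1ccc(C=O)cc1` | starting material |
| 5 | 1-(tert-butoxy)-4-ethynylbenzene | `C#Cc1ccc(OC(C)(C)C)cc1` | intermediate |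
| 6 | (aR)-5,5'',7,7''-tetra-OBn-4',4'''-di-O-t-Bu-8,8''-biflavone | `c1ccccc1COc1cc(OCc2ccccc2)c2c(=O)cc(-c3ccc(OC(C)(C)C)cc3)oc2c1-c1c(OCc2ccccc2)cc(OCc2ccccc2)c2c(=O)cc(-c3ccc(OC(C)(C)C)cc3)oc12` | intermediate |
| 7 | (aR)-4',4'''-di-O-tert-butylcupressuflavone | `Oc1cc(O)c2c(=O)cc(-c3ccc(OC(C)(C)C)cc3)oc2c1-c1c(O)cc(O)c2c(=O)cc(-c3ccc(OC(C)(C)C)cc3)oc12` | intermediate |
| 8 | (aR)-7-O-methyl-4',4'''-di-O-tert-butylcupressuflavone | `COc1cc(O)c2c(=O)cc(-c3ccc(OC(C)(C)C)cc3)oc2c1-c1c(O)cc(O)c2c(=O)cc(-c3ccc(OC(C)(C)C)cc3)oc12` | intermediate |
| 9 | (aR)-cupressuflavone 7-methyl ether | `COc1cc(O)c2c(=O)cc(-c3ccc(O)cc3)oc2c1-c1c(O)cc(O)c2c(=O)cc(-c3ccc(O)cc3)oc12` | target |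

## Totals
- Total steps: 7
- Longest linear sequence: 6 (1 → 2 → 3 → 6 → 7 → 8 → 9)

## Steps most likely to fail
1. **Step 1.** It may give o,p or p,p isomers, low conversion or modest ee. Fallback: drop asymmetric catalysis. Make rac-2 with an achiral oxidant (FeCl3·SiO2 or (t-BuO)2), separate the atropisomers as diastereomeric bis-(1S)-camphanates by crystallisation or chromatography, and release (aR)-2 with K2CO3/MeOH.
2. **Step 4.** The aryl iodide is hindered, electron-rich and di-ortho-substituted. Aminocarbonylation, benzofuran or aurone formation, or mono-annulation could compete. Fallback: avoid Pd/CO, which also bypasses Step 2.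
   - Run a double Mg-mediated ortho-formylation of 2 (MgCl2, Et3N, (CH2O)n).
   - Add the lithium acetylide of 5.
   - Oxidise with MnO2 to the bis-ynone.
   - Close to 6 by Et2NH-triggered 6-endo cyclisation.
3. **Step 6.** Over-methylation or a near-statistical mixture is possible. Fallback: replace the intermolecular methylation with a tether. Close the 7,7''-O–CH2–O bridge (CH2Br2, Cs2CO3, DMF), then reductively cleave one acetal C–O bond (Et3SiH, TiCl4). The bridging carbon then becomes the single OMe, giving exactly one methyl per dimer. The configurational stability of the bridged dioxepine must be checked first.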